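**Retrosynthetic overview**

1. The (E,E)-diene is made last by a Mizoroki–Heck union of the vinyl group on C6 of bromo-oxane 12 with (E)-iodoalkene 24. The two rings are built separately; the cyclohexane ring comes intact from (S)-limonene.
2. Cyclohexane half 24: limonene → trans-diaxial 1,2-diol → isopropenyl turned into the (E)-iodoalkene (ozonolysis, alkyne, carboalumination/iodination) → C2–OH replaced by Br with inversion (cis-bromohydrin).
3. Oxane half 12: C3–Br from C3–OH by inversion; C3–OH from ketone 10 by reagent-controlled reduction; 10 from oxanol 9.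
4. Enabling feature: in the oxane ring, C2 is a fully substituted ketal-type carbon bonded to ring oxygen O1, and its neighbour C3 carries a heteroatom. With O in place of Br, O1–C2(Me)2–C3–O is the retron of an acetal [1,2]-Wittig shift. The C2–C3 bond is therefore made by contracting the seven-membered acetonide (1,3-dioxepane) 6 of a C3/C6 1,4-diol to the six-membered oxane.
5. 6 comes from (R)-linalool (C6 stereocentre and vinyl handle) and 2-methoxypropene (C2 and both methyls). Ring order: oxane ring closed in step 4; cyclohexane ring pre-formed.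

Key step: step 4

Remark (assumption): (R)-linalool and (S)-limonene are taken as enantiopure commercial materials. Locants in the explanations follow the target: oxane O1, C2 (CMe2), C3 (CHBr), C6 (quaternary); cyclohexane C1 (C–OH), C2 (CHBr), C4 (side chain).

**Route**

Step 1
Reactants: 1 (R)-(−)-linalool; 2 2-methoxypropene
Product: 3 (3R)-3-[(2-methoxypropan-2-yl)oxy]-3,7-dimethylocta-1,6-diene
Conditions: 2 (5 equiv), PPTS (2 mol %), CH2Cl2, 0 °C; Et3N quench
Reagents that add atoms: 2-methoxypropene (compound 2), COC(C)=C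
Why: Acid-catalysed addition of the tertiary alcohol to the enol ether (mixed-ketal formation) installs the O1–CMe2 unit at 0 °C, far below the temperature of the competing Claisen (Saucy–Marbet) pathway, and sets no stereocentre.

Step 2
Reactants: 3 (3R)-3-[(2-methoxypropan-2-yl)oxy]-3,7-dimethylocta-1,6-diene
Product: 4 (4R)-4-[(2-methoxypropan-2-yl)oxy]-4-methylhex-5-enal
Conditions: O3 (1 equiv, Sudan Red 7B end point), NaHCO3, CH2Cl2, −78 °C; Me2S, −78 °C → rt
Reagents that add atoms: ozone, [O-][O+]=O
Why: Chemoselective ozonolysis, because the electron-rich trisubstituted alkene reacts much faster than the monosubstituted vinyl group and the buffered aprotic medium preserves the acid-labile mixed ketal.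

Step 3
Reactants: 4 (4R)-4-[(2-methoxypropan-2-yl)oxy]-4-methylhex-5-enal
Product: 6 (7R)-7-ethenyl-2,2,7-trimethyl-4-(tributylstannyl)-1,3-dioxepane (both C4 epimers), via hydroxystannane 5 (not isolated)
Conditions: Bu3SnH, LDA, THF, 0 °C; then 4, −78 °C; H2O; crude 5, PPTS (5 mol %), 4 Å MS, CH2Cl2, 0 °C
Reagents that add atoms: tributyltin hydride, CCCC[SnH](CCCC)CCCC
Why: Addition of tributylstannyllithium to the aldehyde gives the α-hydroxystannane, which closes onto the pendant mixed ketal by acid-catalysed transketalisation (loss of methanol) to the seven-membered acetonide; the stannyl carbinol centre forms as both epimers, which does not matter because it is destroyed in step 4.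

Step 4
Reactants: 6 (7R)-7-ethenyl-2,2,7-trimethyl-4-(tributylstannyl)-1,3-dioxepane
Product: 9 (6R)-6-ethenyl-2,2,6-trimethyloxan-3-ol (both C3 epimers), via lithiodioxepane 7 (not isolated), via lithium oxanolate 8 (not isolated)
Conditions: n-BuLi (1.3 equiv), THF, −78 °C, then −78 → −20 °C; H2O
Reagents that add atoms: none
Why: Proposed new method: tin–lithium exchange converts the C4 stannane of 6 into the unstabilised α-alkoxyalkyllithium 7, whose adjacent acetal O–CMe2 bond homolyses to a tethered pair of a lithium ketyl (future C3) and the tertiary α-oxy radical O1–C•Me2 (future C2), and recombination at carbon gives alkoxide 8, i.e. a [1,2]-Wittig rearrangement. The closest known reaction types are the acetal [1,2]-Wittig rearrangement that turns O-glycosides into C-glycosides and the [1,2]-Wittig shift of α-alkoxyalkyllithiums generated from stannanes; what is new is the ring contraction of a 1,3-dioxepane with an unstabilised carbanion. The oxane ring closes by contraction of the seven-membered ring to a six-membered one: the dioxepane O3–C2 bond breaks, the C2–C4 bond forms by radical–radical recombination across a six-atom chain, and O3 becomes the exocyclic C3 oxygen. The new carbinol centre C3 is not controlled and is erased in step 5, the quaternary C2 is not stereogenic, and C6 keeps its configuration because none of its bonds is touched. The step needs the [1,2]-shift to outrun protonation of 7 and β-scission of the C2 radical (loss of acetone to leave an allyl radical); this should be secured by the tether, which keeps the pair geminate, by the migrating carbon being a tertiary oxygen-substituted radical, and by the absence of an allyl group on the carbanion oxygen, which excludes a [2,3]-path.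

Step 5
Reactants: 9 (6R)-6-ethenyl-2,2,6-trimethyloxan-3-ol
Product: 10 (6R)-6-ethenyl-2,2,6-trimethyloxan-3-one
Conditions: Pr4N[RuO4] (5 mol %), NMO, 4 Å MS, CH2Cl2, rt
Reagents that add atoms: none
Why: Ley–Griffith oxidation converges both C3 epimers on one ketone under neutral conditions that spare the vinyl group and the tertiary allylic ether.

Step 6
Reactants: 10 (6R)-6-ethenyl-2,2,6-trimethyloxan-3-one
Product: 11 (3R,6R)-6-ethenyl-2,2,6-trimethyloxan-3-ol
Conditions: (S)-2-methyl-CBS-oxazaborolidine (20 mol %), catecholborane, toluene, −78 → −40 °C; aq NaOH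
Reagents that add atoms: none
Why: Corey–Bakshi–Shibata reduction under reagent control, with the quaternary C2 as the large and C4H2 as the small ketone substituent, should give the (3R)-alcohol irrespective of the remote C6 centre, and catecholborane leaves the vinyl group unhydroborated.

Step 7
Reactants: 11 (3R,6R)-6-ethenyl-2,2,6-trimethyloxan-3-ol
Product: 12 (3S,6R)-3-bromo-6-ethenyl-2,2,6-trimethyloxane
Conditions: CBr4, (n-C8H17)3P, toluene, 70 °C
Reagents that add atoms: carbon tetrabromide, BrC(Br)(Br)Br
Why: Appel-type bromination, in which bromide displaces the alkoxyphosphonium group by SN2 with inversion (3R → 3S), using the trialkylphosphine variant suited to hindered secondary carbinols next to an ether oxygen.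

Step 8
Reactants: 13 (S)-(−)-limonene
Product: 14 (4S)-limonene 1,2-oxide (both oxirane diastereomers)
Conditions: mCPBA, NaHCO3, CH2Cl2, 0 °C
Reagents that add atoms: 3-chloroperbenzoic acid, OOC(=O)c1cccc(Cl)c1
Why: Prilezhaev epoxidation is selective for the more electron-rich trisubstituted ring alkene; the diastereomer mixture does not matter because step 9 converges it.

Step 9
Reactants: 14 (4S)-limonene 1,2-oxide
Product: 15 (1R,2R,4S)-1-methyl-4-(prop-1-en-2-yl)cyclohexane-1,2-diol
Conditions: H2SO4 (1 % aq), THF, 0 °C → rt; recrystallisation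
Reagents that add atoms: water, O
Why: Acid-catalysed trans-diaxial epoxide hydrolysis, in which the diastereomer with the oxirane oxygen syn to the isopropenyl group is opened at C2 and the anti diastereomer at C1, so both should converge on the same diaxial diol (C1–OH cis and C2–OH trans to the isopropenyl group).

Step 10
Reactants: 15 (1R,2R,4S)-1-methyl-4-(prop-1-en-2-yl)cyclohexane-1,2-diol
Product: 16 (1R,2R,4S)-4-acetyl-1-methylcyclohexane-1,2-diol
Conditions: O3, CH2Cl2/MeOH, −78 °C; Me2S
Reagents that add atoms: ozone, [O-][O+]=O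
Why: Ozonolysis of the only alkene (1,1-disubstituted) gives the methyl ketone with loss of formaldehyde and touches no stereocentre.

Step 11
Reactants: 16 (1R,2R,4S)-4-acetyl-1-methylcyclohexane-1,2-diol
Product: 17 (1R,2R,4S)-4-acetyl-1-methyl-1,2-bis(triethylsilyloxy)cyclohexane
Conditions: TESOTf (2.5 equiv), 2,6-lutidine, CH2Cl2, −78 → 0 °C
Reagents that add atoms: triethylsilyl trifluoromethanesulfonate, CC[Si](CC)(CC)OS(=O)(=O)C(F)(F)F
Why: Silylation with the silyl triflate protects both the secondary and the hindered tertiary hydroxyl against the strong base and the organoaluminium reagent of steps 12 and 13.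

Step 12
Reactants: 17 (1R,2R,4S)-4-acetyl-1-methyl-1,2-bis(triethylsilyloxy)cyclohexane
Product: 19 (1R,2R,4S)-4-ethynyl-1-methyl-1,2-bis(triethylsilyloxy)cyclohexane, via enol phosphate 18 (not isolated)
Conditions: LDA, THF, −78 °C; ClP(O)(OEt)2; then LDA (2.3 equiv), −78 °C → rt; H2O
Reagents that add atoms: none
Why: Kinetic deprotonation at the methyl group, O-phosphorylation and base-induced elimination of the enol phosphate give the terminal alkyne (methyl ketone to alkyne conversion), and C4 is not at risk because its equatorial configuration is the thermodynamically preferred one.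

Step 13
Reactants: 19 (1R,2R,4S)-4-ethynyl-1-methyl-1,2-bis(triethylsilyloxy)cyclohexane
Product: 21 (1R,2R,4S)-4-[(E)-1-iodoprop-1-en-2-yl]-1-methyl-1,2-bis(triethylsilyloxy)cyclohexane, via alkenylalane 20 (not isolated)
Conditions: Me3Al (3 equiv), Cp2ZrCl2 (0.3 equiv), CH2Cl2, 0 °C → rt; then I2, THF, −30 °C
Reagents that add atoms: trimethylaluminium, C[Al](C)C; iodine, II
Why: Negishi zirconium-catalysed carboalumination adds methyl and aluminium syn across the alkyne with methyl on the internal carbon, and iodinolysis with retention gives the (E)-trisubstituted iodoalkene.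

Step 14
Reactants: 21 (1R,2R,4S)-4-[(E)-1-iodoprop-1-en-2-yl]-1-methyl-1,2-bis(triethylsilyloxy)cyclohexane
Product: 22 (1R,2R,5S)-5-[(E)-1-iodoprop-1-en-2-yl]-2-methyl-2-(triethylsilyloxy)cyclohexan-1-ol
Conditions: PPTS, MeOH/CH2Cl2, 0 °C
Reagents that add atoms: none
Why: Acid-catalysed methanolysis removes the less hindered secondary silyl ether selectively, leaving the tertiary silyl ether in place.

Step 15
Reactants: 22 (1R,2R,5S)-5-[(E)-1-iodoprop-1-en-2-yl]-2-methyl-2-(triethylsilyloxy)cyclohexan-1-ol
Product: 23 {[(1R,2S,4S)-2-bromo-4-[(E)-1-iodoprop-1-en-2-yl]-1-methylcyclohexyl]oxy}triethylsilane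
Conditions: CBr4, (n-C8H17)3P, toluene, 60 °C
Reagents that add atoms: carbon tetrabromide, BrC(Br)(Br)Br
Why: Appel-type bromination, in which bromide displaces the axial alkoxyphosphonium group at C2 by SN2 with inversion (R → S) to place the bromide equatorial and cis to the C1 oxygen, while the silyl group stops the trans-diaxial tertiary oxygen from closing an epoxide.

Step 16
Reactants: 23 {[(1R,2S,4S)-2-bromo-4-[(E)-1-iodoprop-1-en-2-yl]-1-methylcyclohexyl]oxy}triethylsilane
Product: 24 (1R,2S,4S)-2-bromo-4-[(E)-1-iodoprop-1-en-2-yl]-1-methylcyclohexan-1-ol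
Conditions: HF·pyridine, pyridine, THF, 0 °C → rt
Reagents that add atoms: none
Why: Fluoride cleavage of the tertiary silyl ether under buffered conditions; the cis-bromohydrin cannot close to an epoxide, so the C–Br bond is safe.

Step 17
Reactants: 12 (3S,6R)-3-bromo-6-ethenyl-2,2,6-trimethyloxane; 24 (1R,2S,4S)-2-bromo-4-[(E)-1-iodoprop-1-en-2-yl]-1-methylcyclohexan-1-ol
Product: 25 (1R,2S,4S)-2-bromo-4-[(2E,4E)-5-[(2R,5S)-5-bromo-2,6,6-trimethyloxan-2-yl]penta-2,4-dien-2-yl]-1-methylcyclohexan-1-ol
Conditions: Pd(OAc)2 (10 mol %), n-Bu4NCl, NaHCO3, DMF, 50 °C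
Reagents that add atoms: none
Why: Mizoroki–Heck reaction, in which zerovalent palladium inserts into the alkenyl C–I bond with retention, carbopalladation places the alkenyl group on the terminal vinyl carbon, and β-hydride elimination can occur only toward the new bond because C6 is quaternary, giving the (E,E)-diene while the secondary alkyl bromides stay inert.

**Compound list**

1 | (R)-(−)-linalool | C=C[C@](C)(O)CCC=C(C)C | starting material
2 | 2-methoxypropene | COC(C)=C | starting material
3 | (3R)-3-[(2-methoxypropan-2-yl)oxy]-3,7-dimethylocta-1,6-diene | C=C[C@](C)(OC(C)(C)OC)CCC=C(C)C | intermediate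
4 | (4R)-4-[(2-methoxypropan-2-yl)oxy]-4-methylhex-5-enal | C=C[C@](C)(OC(C)(C)OC)CCC=O | intermediate
5 | (4R)-4-[(2-methoxypropan-2-yl)oxy]-4-methyl-1-(tributylstannyl)hex-5-en-1-ol (C1 epimers) | C=C[C@](C)(OC(C)(C)OC)CCC(O)[Sn](CCCC)(CCCC)CCCC | intermediate
6 | (7R)-7-ethenyl-2,2,7-trimethyl-4-(tributylstannyl)-1,3-dioxepane (C4 epimers) | C=C[C@@]1(C)CCC([Sn](CCCC)(CCCC)CCCC)OC(C)(C)O1 | intermediate
7 | (7R)-7-ethenyl-4-lithio-2,2,7-trimethyl-1,3-dioxepane | C=C[C@@]1(C)CCC([Li])OC(C)(C)O1 | intermediate
8 | lithium (6R)-6-ethenyl-2,2,6-trimethyloxan-3-olate | C=C[C@@]1(C)CCC(O[Li])C(C)(C)O1 | intermediate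
9 | (6R)-6-ethenyl-2,2,6-trimethyloxan-3-ol (C3 epimers) | C=C[C@@]1(C)CCC(O)C(C)(C)O1 | intermediate
10 | (6R)-6-ethenyl-2,2,6-trimethyloxan-3-one | C=C[C@@]1(C)CCC(=O)C(C)(C)O1 | intermediate
11 | (3R,6R)-6-ethenyl-2,2,6-trimethyloxan-3-ol | C=C[C@@]1(C)CC[C@@H](O)C(C)(C)O1 | intermediate
12 | (3S,6R)-3-bromo-6-ethenyl-2,2,6-trimethyloxane | C=C[C@@]1(C)CC[C@H](Br)C(C)(C)O1 | intermediate
13 | (S)-(−)-limonene | CC1=CC[C@H](CC1)C(C)=C | starting material
14 | (4S)-1-methyl-4-(prop-1-en-2-yl)-7-oxabicyclo[4.1.0]heptane (limonene 1,2-oxide, both oxirane diastereomers) | CC(=C)[C@H]1CCC2(C)OC2C1 | intermediate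
15 | (1R,2R,4S)-1-methyl-4-(prop-1-en-2-yl)cyclohexane-1,2-diol | CC(=C)[C@H]1CC[C@@](C)(O)[C@H](O)C1 | intermediate
16 | (1R,2R,4S)-4-acetyl-1-methylcyclohexane-1,2-diol | CC(=O)[C@H]1CC[C@@](C)(O)[C@H](O)C1 | intermediate
17 | (1R,2R,4S)-4-acetyl-1-methyl-1,2-bis(triethylsilyloxy)cyclohexane | CC(=O)[C@H]1CC[C@@](C)(O[Si](CC)(CC)CC)[C@H](O[Si](CC)(CC)CC)C1 | intermediate
18 | diethyl 1-[(1S,3R,4R)-4-methyl-3,4-bis(triethylsilyloxy)cyclohexyl]ethenyl phosphate | C=C(OP(=O)(OCC)OCC)[C@H]1CC[C@@](C)(O[Si](CC)(CC)CC)[C@H](O[Si](CC)(CC)CC)C1 | intermediate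
19 | (1R,2R,4S)-4-ethynyl-1-methyl-1,2-bis(triethylsilyloxy)cyclohexane | C#C[C@H]1CC[C@@](C)(O[Si](CC)(CC)CC)[C@H](O[Si](CC)(CC)CC)C1 | intermediate
20 | dimethyl{(E)-2-[(1S,3R,4R)-4-methyl-3,4-bis(triethylsilyloxy)cyclohexyl]prop-1-en-1-yl}alane | C/C(=C\[Al](C)C)[C@H]1CC[C@@](C)(O[Si](CC)(CC)CC)[C@H](O[Si](CC)(CC)CC)C1 | intermediate
21 | (1R,2R,4S)-4-[(E)-1-iodoprop-1-en-2-yl]-1-methyl-1,2-bis(triethylsilyloxy)cyclohexane | C/C(=C\I)[C@H]1CC[C@@](C)(O[Si](CC)(CC)CC)[C@H](O[Si](CC)(CC)CC)C1 | intermediate
22 | (1R,2R,5S)-5-[(E)-1-iodoprop-1-en-2-yl]-2-methyl-2-(triethylsilyloxy)cyclohexan-1-ol | C/C(=C\I)[C@H]1CC[C@@](C)(O[Si](CC)(CC)CC)[C@H](O)C1 | intermediate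
23 | {[(1R,2S,4S)-2-bromo-4-[(E)-1-iodoprop-1-en-2-yl]-1-methylcyclohexyl]oxy}triethylsilane | C/C(=C\I)[C@H]1CC[C@@](C)(O[Si](CC)(CC)CC)[C@@H](Br)C1 | intermediate
24 | (1R,2S,4S)-2-bromo-4-[(E)-1-iodoprop-1-en-2-yl]-1-methylcyclohexan-1-ol | C/C(=C\I)[C@H]1CC[C@@](C)(O)[C@@H](Br)C1 | intermediate
25 | (1R,2S,4S)-2-bromo-4-[(2E,4E)-5-[(2R,5S)-5-bromo-2,6,6-trimethyloxan-2-yl]penta-2,4-dien-2-yl]-1-methylcyclohexan-1-ol | C/C(=C\C=C\[C@@]1(C)CC[C@H](Br)C(C)(C)O1)[C@H]1CC[C@@](C)(O)[C@@H](Br)C1 | target

**Step count**

Total steps: 17 (steps 1–7 oxane half, steps 8–16 cyclohexane half, step 17 union). Longest linear sequence: 10 steps (13 → 25 through steps 8–17).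

**Steps most likely to fail, with fallbacks**

Step 4 (proposed new method). After tin–lithium exchange the carbanion may be protonated by the solvent, or the radical pair may escape recombination (β-scission of the C2 radical with loss of acetone), so that no C2–C3 bond forms. The fallback uses known chemistry and closes the ring at O1–C2 instead. It sets out from (R)-linalool 1: peracid epoxidation of the trisubstituted alkene (mCPBA, NaHCO3, CH2Cl2, 0 °C) gives (3R)-5-(3,3-dimethyloxiran-2-yl)-3-methylpent-1-en-3-ol F1. Acid catalysis (camphorsulfonic acid, CH2Cl2) then makes the tertiary hydroxyl open the epoxide; the 6-endo mode gives oxanol 9, expected beside the furanoid isomers and separated from them by chromatography. The route is rejoined at 9, before step 5.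

Step 7. Backside displacement at the neopentyl-type C3 is slow, so elimination toward C3=C4, participation of the ring oxygen (retention or ring contraction) or a 1,2-methyl shift may outrun the substitution. The fallback makes the participation the productive path and sets out from ketone 10. Reduction with the enantiomeric (R)-oxazaborolidine and catecholborane should give the C3 epimer, (3S,6R)-6-ethenyl-2,2,6-trimethyloxan-3-ol F2. Triflation (Tf2O, 2,6-di-tert-butylpyridine, CH2Cl2, −78 °C) gives (3S,6R)-6-ethenyl-2,2,6-trimethyloxan-3-yl trifluoromethanesulfonate F3. Its equatorial C3–O bond lies antiperiplanar to the ring C2–O1 bond, so O1 assists ionisation to a bicyclic oxiranium ion. Bromide (n-Bu4NBr, −78 °C → rt) opens this ion at C3 with a second inversion, i.e. net retention, to give bromide 12. Bromide captured at C2 instead gives the ring-contracted (2R,5R)-2-(2-bromopropan-2-yl)-5-ethenyl-5-methyloxolane F4, which should re-ionise through the same oxiranium ion on warming and drain to 12. The route is rejoined at 12, before step 17.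

Step 15. Substitution at C2 is retarded by the trans-axial silyloxy group on C1, so E2 elimination toward C2=C3, or loss of the silyl group with epoxide closure, may compete. The fallback ties both oxygens into a cyclic sulfate, so that no silyl group sits next to the reacting carbon, and sets out from 21. Global desilylation (HF·pyridine, THF) gives (1R,2R,4S)-4-[(E)-1-iodoprop-1-en-2-yl]-1-methylcyclohexane-1,2-diol F5. 1,1'-Sulfonyldiimidazole and NaH in THF close the trans-fused cyclic sulfate (3aR,6S,7aR)-6-[(E)-1-iodoprop-1-en-2-yl]-3a-methylhexahydro-1,3,2-benzodioxathiole 2,2-dioxide F6. LiBr in THF should open it at the secondary carbon with inversion to (1R,2S,4S)-2-bromo-4-[(E)-1-iodoprop-1-en-2-yl]-1-methylcyclohexyl hydrogen sulfate F7, which is hydrolysed (cat. H2SO4, THF/H2O) to bromohydrin 24. The route is rejoined at 24, before step 17.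

**Further compounds**

F1 | step 4 | (3R)-5-(3,3-dimethyloxiran-2-yl)-3-methylpent-1-en-3-ol (oxirane epimers) | C=C[C@](C)(O)CCC1OC1(C)C
F2 | step 7 | (3S,6R)-6-ethenyl-2,2,6-trimethyloxan-3-ol | C=C[C@@]1(C)CC[C@H](O)C(C)(C)O1
F3 | step 7 | (3S,6R)-6-ethenyl-2,2,6-trimethyloxan-3-yl trifluoromethanesulfonate | C=C[C@@]1(C)CC[C@H](OS(=O)(=O)C(F)(F)F)C(C)(C)O1
F4 | step 7 | (2R,5R)-2-(2-bromopropan-2-yl)-5-ethenyl-5-methyloxolane | C=C[C@@]1(C)CC[C@H](C(C)(C)Br)O1
F5 | step 15 | (1R,2R,4S)-4-[(E)-1-iodoprop-1-en-2-yl]-1-methylcyclohexane-1,2-diol | C/C(=C\I)[C@H]1CC[C@@](C)(O)[C@H](O)C1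
F6 | step 15 | (3aR,6S,7aR)-6-[(E)-1-iodoprop-1-en-2-yl]-3a-methylhexahydro-1,3,2-benzodioxathiole 2,2-dioxide | C/C(=C\I)[C@H]1CC[C@@]2(C)OS(=O)(=O)O[C@@H]2C1
F7 | step 15 | (1R,2S,4S)-2-bromo-4-[(E)-1-iodoprop-1-en-2-yl]-1-methylcyclohexyl hydrogen sulfate | C/C(=C\I)[C@H]1CC[C@@](C)(OS(=O)(=O)O)[C@@H](Br)C1
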